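**Plan**

- In the target, the upper unit is 2,3-cis-3,4-cis (all-cis), the lower unit is (2R,3R) and carries the gallate on its C3.
- Retrosynthetic cuts, in order: all ArCH2–O and Si–O bonds (deprotection); the upper C3 carbinol (inversion through the 3-ketone); the interflavan C4–C8 bond; in ring C of the lower unit the C4–C4a bond together with the C3–O(gallate) bond, which leads back to a cis-2-aryl-3-(hydroxymethyl)-2,3-dihydrobenzofuran; then its C2–C3 bond (carbenoid C–H insertion into the ring B benzyl ether), the ArO–CH2 bond and the aryl–CO bond.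
- Enabling feature: ring A of the lower unit is a phloroglucinol ring, and its C4a is ortho, ortho and para to O1, O5 and O7. This ipso carbon can bridge from C3 to an exocyclic CH2 as a phenonium ion, so C4 is inserted between C3 and C4a while the gallate enters at C3.
- Forward order: bis-silylated phloroglucinol → ortho-hydroxyaryl glyoxylate → ether with the gallic-acid-derived benzyl alcohol → aryldiazoacetate → dihydrobenzofuran (five-membered ring first) → ring expansion to ring C with the gallate in place → coupling at C8 to a catechin-derived C4 cation → C3 inversion of the upper unit → desilylation → hydrogenolysis.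
- Stereochemistry: lower C2 and C3 come from the chiral dirhodium catalyst (cis insertion) and from stereospecific inversion at C3 in the ring expansion. Upper C2 comes from (+)-catechin, upper C4 is directed trans by the catechin C3 oxygen, and upper C3 is then inverted by oxidation and hydride delivery to the face away from both aryl groups.

Key step: step 8

Assumption: Rh2(R-PTTL)4 is taken to be the catalyst antipode that leads to the (2S,3R) ester 10; if the sense of induction is the opposite, Rh2(S-PTTL)4 is used and nothing else changes.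

**Route**

Step 1
Reactants: 1 3,4,5-tris(benzyloxy)benzoic acid
Product: 2 3,4,5-tris(benzyloxy)benzyl alcohol
Conditions: LiAlH4, THF, 0 °C to reflux; aqueous work-up
Reagents that add atoms: none
Why: Hydride reduction of a carboxylic acid to the primary alcohol (LiAlH4 reduction); benzyl ethers are inert.

Step 2
Reactants: 3 phloroglucinol
Product: 4 3,5-bis(triisopropylsilyloxy)phenol
Conditions: i-Pr3SiCl (2.0 equiv), imidazole, DMF, 0 °C to rt; chromatography
Reagents that add atoms: triisopropylsilyl chloride, CC(C)[Si](Cl)(C(C)C)C(C)C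
Why: Silylation of phenols with a silyl chloride and imidazole, in which two equivalents should make the bis-ether the main component of a separable statistical mixture; the silyl ethers are chosen because they carry no C–H bond that a carbenoid can reach in the 1,5 mode.

Step 3
Reactants: 4 3,5-bis(triisopropylsilyloxy)phenol
Product: 6 methyl 2-[2-hydroxy-4,6-bis(triisopropylsilyloxy)phenyl]-2-oxoacetate, via benzofuran-2,3-dione 5 (not isolated)
Conditions: (COCl)2 (1.2 equiv), Et2O, 0 °C to rt; evaporation; then MeOH, pyridine (cat.), CH2Cl2, 0 °C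
Reagents that add atoms: oxalyl chloride, O=C(Cl)C(Cl)=O; methanol, CO
Why: Acylation of an electron-rich phenol with oxalyl chloride (Friedel–Crafts acylation plus lactonisation) closes the benzofuran-2,3-dione, which fixes the new aryl–CO bond ortho to the phenol oxygen (the two ortho positions are equivalent, the position between the two silyl ethers is shielded and cannot lactonise), and methanol then opens the activated aryl ester.

Step 4
Reactants: 6 methyl 2-[2-hydroxy-4,6-bis(triisopropylsilyloxy)phenyl]-2-oxoacetate; 2 3,4,5-tris(benzyloxy)benzyl alcohol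
Product: 7 methyl arylglyoxylate with the 3,4,5-tris(benzyloxy)benzyl ether ortho to the keto ester
Conditions: PPh3, DIAD (added last), THF, 0 °C to rt
Reagents that add atoms: none
Why: Mitsunobu etherification of the acidic ortho-acyl phenol with a primary benzylic alcohol under neutral conditions that should spare the aryl silyl ethers; only this oxygen receives the benzylic group that later becomes C2 and ring B.

Step 5
Reactants: 7 methyl arylglyoxylate
Product: 9 methyl aryldiazoacetate, via tosylhydrazone 8 (not isolated)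
Conditions: TsNHNH2, toluene, 70 °C; then DBU, dry CH2Cl2, 0 °C to rt
Reagents that add atoms: p-toluenesulfonyl hydrazide, Cc1ccc(cc1)S(=O)(=O)NN
Why: Hydrazone condensation and Bamford–Stevens elimination of sulfinate, the standard way from an aryl glyoxylate to an aryldiazoacetate.

Step 6
Reactants: 9 methyl aryldiazoacetate
Product: 10 methyl (2S,3R)-cis-2-aryl-2,3-dihydrobenzofuran-3-carboxylate
Conditions: Rh2(R-PTTL)4 [dirhodium tetrakis(N-phthaloyl-(R)-tert-leucinate)] (1 mol %), toluene, −60 to −20 °C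
Reagents that add atoms: none
Why: Intramolecular 1,5 C–H insertion of a divalent rhodium carbenoid into the benzylic C–H of the ortho ether; the other ortho substituent is a silyl ether with no C–H bond in reach of the 1,5 mode, so one constitution results, the concerted insertion gives the kinetic cis ring, and the chiral carboxylate ligands set C2 and C3.

Step 7
Reactants: 10 methyl (2S,3R)-cis-2-aryl-2,3-dihydrobenzofuran-3-carboxylate
Product: 11 (2S,3S)-cis-2-aryl-3-(hydroxymethyl)-2,3-dihydrobenzofuran
Conditions: i-Bu2AlH (3 equiv), CH2Cl2, −78 °C; aqueous work-up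
Reagents that add atoms: none
Why: Ester reduction with a Lewis acidic, non-basic hydride at low temperature, so the epimerisable C3 should keep its cis configuration.

Step 8
Reactants: 11 (2S,3S)-cis-2-aryl-3-(hydroxymethyl)-2,3-dihydrobenzofuran; 1 3,4,5-tris(benzyloxy)benzoic acid
Product: 14 protected (2R,3R)-epigallocatechin 3-O-gallate, via primary triflate 12 (not isolated), via phenonium triflate 13 (not isolated)
Conditions: Tf2O (1.05 equiv), 2,6-di-tert-butyl-4-methylpyridine, CH2Cl2, −78 °C; then 1 (2 equiv), i-Pr2NEt, −78 to −20 °C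
Reagents that add atoms: none
Why: Proposed new method: O-triflation makes the CH2 an electrophile that the ipso carbon C3a of ring A (ortho, ortho and para to the ring oxygen and the two silyloxy groups) captures by Ar1-3 participation to give the cyclopropane-fused arenium (phenonium) ion 13; the carboxylate of 1 then opens the three-membered ring at the ring carbon C3 with inversion, so the C3–C3a bond is exchanged for C3–O and the former CH2 is inserted between C3 and ring A as C4, which turns the dihydrofuran into the chroman ring. The closest known reaction types are the stereospecific phenonium (neophyl-type) rearrangement of 2-arylalkyl sulfonates and the radical neophyl expansion of dihydrobenzofuran-3-ylmethyl to chroman-3-yl; the cationic version with carboxylate capture on a 2-aryl-dihydrobenzofuran is the untested part. The cyclopropane closes in the 3-exo-tet mode, and the six-membered ring is not closed as such but arises by cleavage of the bond shared by the three- and five-membered rings. The new stereocentre C3 is set by C3 of 11 through backside attack anti to the departing aryl carbon while C2 is untouched, so the cis precursor should give the 2,3-cis (2R,3R) gallate. The step needs opening at C3 and not at the CH2, which would keep the five-membered ring: the secondary carbon carries more positive charge, cleavage of the shared bond releases the bicyclo[3.1.0] strain, and the cis 2-aryl group screens the backside of the CH2. Neither O1 nor ring B is antiperiplanar to the breaking bond, so no competing 1,2-shift to an isoflavan or to a benzylic cation is expected.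

Step 9
Reactants: 15 (+)-catechin
Product: 16 5,7,3',4'-tetra-O-benzyl-(+)-catechin
Conditions: BnBr (4.4 equiv), K2CO3, DMF, 0 °C to rt
Reagents that add atoms: benzyl bromide, BrCc1ccccc1
Why: Williamson benzylation of the four phenols, which are far more acidic than the secondary alcohol.

Step 10
Reactants: 16 5,7,3',4'-tetra-O-benzyl-(+)-catechin
Product: 17 (2R,3S,4S)-4-(2-ethoxyethoxy)-5,7,3',4'-tetra-O-benzylcatechin
Conditions: DDQ (2 equiv), 2-ethoxyethanol, CH2Cl2, rt
Reagents that add atoms: 2-ethoxyethanol, CCOCCO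
Why: DDQ oxidation of the benzylic C4 next to the electron-rich ring A to a quinone methide cation that the alcohol traps; the C4 configuration is of no consequence because this centre ionises again in step 11.

Step 11
Reactants: 17 (2R,3S,4S)-4-(2-ethoxyethoxy)-5,7,3',4'-tetra-O-benzylcatechin; 14 protected (2R,3R)-epigallocatechin 3-O-gallate (1.3 equiv)
Product: 18 protected catechin-(4α→8)-epigallocatechin gallate with free upper 3-OH
Conditions: TMSOTf (0.2 equiv), CH2Cl2, −78 °C
Reagents that add atoms: none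
Why: Lewis-acid-promoted Friedel–Crafts coupling of a flavan-4-yl cation with the ring A nucleophile; C8 (between the ring oxygen and one silyl ether) should react rather than C6 (between two triisopropylsilyl ethers), and the arene should enter anti to the 3β-hydroxyl of the 2,3-trans unit to give the 3,4-trans 4α bond.

Step 12
Reactants: 18 protected catechin-(4α→8)-epigallocatechin gallate with free upper 3-OH
Product: 19 upper-unit 3-ketone
Conditions: Dess–Martin periodinane, pyridine, CH2Cl2, 0 °C to rt
Reagents that add atoms: none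
Why: Dess–Martin oxidation of the only free hydroxyl under buffered, non-basic conditions, which should leave the acidic C2 and C4 hydrogens alone; the 2,4-cis arrangement of the aryl groups is also expected to be the more stable one.

Step 13
Reactants: 19 upper-unit 3-ketone
Product: 20 protected form of the target (upper unit all-cis)
Conditions: LiBH(s-Bu)3 (L-Selectride), THF, −78 °C; H2O
Reagents that add atoms: none
Why: Bulky hydride reduction, the same reaction type that turns catechin-type 3-ketones into epicatechin-type alcohols; both aryl groups lie on the α-face, so hydride should arrive from the β-face and give the 3α-hydroxyl cis to both, while the hindered aryl ester and the aryl silyl ethers are expected to survive at −78 °C.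

Step 14
Reactants: 20 protected form of the target (upper unit all-cis)
Product: 21 5,7-diphenol of the lower unit with all benzyl ethers in place
Conditions: Bu4NF (2.2 equiv), AcOH (2.5 equiv), THF, 0 °C
Reagents that add atoms: none
Why: Fluoride cleavage of the two aryl silyl ethers, buffered with acetic acid so that the gallate ester and the C2 centres are not exposed to phenoxide or basic fluoride; the benzyl ethers are untouched.

Step 15
Reactants: 21 5,7-diphenol of the lower unit with all benzyl ethers in place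
Product: 22 target
Conditions: H2 (1 atm), Pd(OH)2/C, THF/MeOH/H2O, rt
Reagents that add atoms: none
Why: Hydrogenolysis of the ten benzyl ethers; the ester and the interflavan bond are stable under these neutral conditions.

**Compound list**

1 | 3,4,5-tris(benzyloxy)benzoic acid | OC(=O)c1cc(OCc2ccccc2)c(OCc2ccccc2)c(OCc2ccccc2)c1 | starting material
2 | 3,4,5-tris(benzyloxy)benzyl alcohol | OCc1cc(OCc2ccccc2)c(OCc2ccccc2)c(OCc2ccccc2)c1 | intermediate
3 | phloroglucinol (benzene-1,3,5-triol) | Oc1cc(O)cc(O)c1 | starting material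
4 | 3,5-bis(triisopropylsilyloxy)phenol | Oc1cc(O[Si](C(C)C)(C(C)C)C(C)C)cc(O[Si](C(C)C)(C(C)C)C(C)C)c1 | intermediate
5 | 4,6-bis(triisopropylsilyloxy)benzofuran-2,3-dione | O=C1Oc2cc(O[Si](C(C)C)(C(C)C)C(C)C)cc(O[Si](C(C)C)(C(C)C)C(C)C)c2C1=O | intermediate (not isolated)
6 | methyl 2-[2-hydroxy-4,6-bis(triisopropylsilyloxy)phenyl]-2-oxoacetate | COC(=O)C(=O)c1c(O)cc(O[Si](C(C)C)(C(C)C)C(C)C)cc1O[Si](C(C)C)(C(C)C)C(C)C | intermediate
7 | methyl 2-oxo-2-[2-{[3,4,5-tris(benzyloxy)benzyl]oxy}-4,6-bis(triisopropylsilyloxy)phenyl]acetate | COC(=O)C(=O)c1c(OCc2cc(OCc3ccccc3)c(OCc3ccccc3)c(OCc3ccccc3)c2)cc(O[Si](C(C)C)(C(C)C)C(C)C)cc1O[Si](C(C)C)(C(C)C)C(C)C | intermediate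
8 | N-tosylhydrazone of 7 | COC(=O)C(=NNS(=O)(=O)c1ccc(C)cc1)c1c(OCc2cc(OCc3ccccc3)c(OCc3ccccc3)c(OCc3ccccc3)c2)cc(O[Si](C(C)C)(C(C)C)C(C)C)cc1O[Si](C(C)C)(C(C)C)C(C)C | intermediate (not isolated)
9 | methyl 2-diazo-2-[2-{[3,4,5-tris(benzyloxy)benzyl]oxy}-4,6-bis(triisopropylsilyloxy)phenyl]acetate | COC(=O)C(=[N+]=[N-])c1c(OCc2cc(OCc3ccccc3)c(OCc3ccccc3)c(OCc3ccccc3)c2)cc(O[Si](C(C)C)(C(C)C)C(C)C)cc1O[Si](C(C)C)(C(C)C)C(C)C | intermediate
10 | methyl (2S,3R)-2-[3,4,5-tris(benzyloxy)phenyl]-4,6-bis(triisopropylsilyloxy)-2,3-dihydrobenzofuran-3-carboxylate (2,3-cis) | COC(=O)[C@@H]1c2c(O[Si](C(C)C)(C(C)C)C(C)C)cc(O[Si](C(C)C)(C(C)C)C(C)C)cc2O[C@@H]1c1cc(OCc2ccccc2)c(OCc2ccccc2)c(OCc2ccccc2)c1 | intermediate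
11 | [(2S,3S)-2-[3,4,5-tris(benzyloxy)phenyl]-4,6-bis(triisopropylsilyloxy)-2,3-dihydrobenzofuran-3-yl]methanol (2,3-cis) | OC[C@@H]1c2c(O[Si](C(C)C)(C(C)C)C(C)C)cc(O[Si](C(C)C)(C(C)C)C(C)C)cc2O[C@@H]1c1cc(OCc2ccccc2)c(OCc2ccccc2)c(OCc2ccccc2)c1 | intermediate
12 | trifluoromethanesulfonate of 11 | O=S(=O)(OC[C@@H]1c2c(O[Si](C(C)C)(C(C)C)C(C)C)cc(O[Si](C(C)C)(C(C)C)C(C)C)cc2O[C@@H]1c1cc(OCc2ccccc2)c(OCc2ccccc2)c(OCc2ccccc2)c1)C(F)(F)F | intermediate (not isolated)
13 | phenonium triflate: cyclopropane-fused arenium ion in which the ring A ipso carbon bridges C3 and the former CH2 (drawn with the charge on the ring oxygen) | C1[C@H]2[C@@H](c4cc(OCc5ccccc5)c(OCc5ccccc5)c(OCc5ccccc5)c4)[O+]=C3C=C(O[Si](C(C)C)(C(C)C)C(C)C)C=C(O[Si](C(C)C)(C(C)C)C(C)C)[C@]123.[O-]S(=O)(=O)C(F)(F)F | intermediate (not isolated)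
14 | (2R,3R)-2-[3,4,5-tris(benzyloxy)phenyl]-5,7-bis(triisopropylsilyloxy)chroman-3-yl 3,4,5-tris(benzyloxy)benzoate (2,3-cis) | O=C(O[C@@H]1Cc2c(O[Si](C(C)C)(C(C)C)C(C)C)cc(O[Si](C(C)C)(C(C)C)C(C)C)cc2O[C@@H]1c1cc(OCc2ccccc2)c(OCc2ccccc2)c(OCc2ccccc2)c1)c1cc(OCc2ccccc2)c(OCc2ccccc2)c(OCc2ccccc2)c1 | intermediate
15 | (+)-catechin, (2R,3S) | O[C@H]1Cc2c(O)cc(O)cc2O[C@@H]1c1ccc(O)c(O)c1 | starting material
16 | 5,7,3',4'-tetra-O-benzyl-(+)-catechin | O[C@H]1Cc2c(OCc3ccccc3)cc(OCc3ccccc3)cc2O[C@@H]1c1ccc(OCc2ccccc2)c(OCc2ccccc2)c1 | intermediate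
17 | (2R,3S,4S)-4-(2-ethoxyethoxy)-5,7,3',4'-tetra-O-benzylcatechin | CCOCCO[C@@H]1[C@H](O)[C@@H](c2ccc(OCc3ccccc3)c(OCc3ccccc3)c2)Oc2cc(OCc3ccccc3)cc(OCc3ccccc3)c21 | intermediate
18 | protected catechin-(4α→8)-epigallocatechin 3-O-gallate: upper unit 2,3-trans-3,4-trans with free 3-OH, lower unit as in 14 | O=C(O[C@@H]1Cc2c(O[Si](C(C)C)(C(C)C)C(C)C)cc(O[Si](C(C)C)(C(C)C)C(C)C)c([C@@H]3c4c(OCc5ccccc5)cc(OCc5ccccc5)cc4O[C@H](c4ccc(OCc5ccccc5)c(OCc5ccccc5)c4)[C@H]3O)c2O[C@@H]1c1cc(OCc2ccccc2)c(OCc2ccccc2)c(OCc2ccccc2)c1)c1cc(OCc2ccccc2)c(OCc2ccccc2)c(OCc2ccccc2)c1 | intermediate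
19 | 3-ketone of 18 (upper unit 2,4-cis-diaryl chroman-3-one) | O=C(O[C@@H]1Cc2c(O[Si](C(C)C)(C(C)C)C(C)C)cc(O[Si](C(C)C)(C(C)C)C(C)C)c([C@@H]3c4c(OCc5ccccc5)cc(OCc5ccccc5)cc4O[C@H](c4ccc(OCc5ccccc5)c(OCc5ccccc5)c4)C3=O)c2O[C@@H]1c1cc(OCc2ccccc2)c(OCc2ccccc2)c(OCc2ccccc2)c1)c1cc(OCc2ccccc2)c(OCc2ccccc2)c(OCc2ccccc2)c1 | intermediate
20 | protected form of the target: upper unit 2,3-cis-3,4-cis with free 3α-OH | O=C(O[C@@H]1Cc2c(O[Si](C(C)C)(C(C)C)C(C)C)cc(O[Si](C(C)C)(C(C)C)C(C)C)c([C@@H]3c4c(OCc5ccccc5)cc(OCc5ccccc5)cc4O[C@H](c4ccc(OCc5ccccc5)c(OCc5ccccc5)c4)[C@@H]3O)c2O[C@@H]1c1cc(OCc2ccccc2)c(OCc2ccccc2)c(OCc2ccccc2)c1)c1cc(OCc2ccccc2)c(OCc2ccccc2)c(OCc2ccccc2)c1 | intermediate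
21 | deca-O-benzyl derivative of the target with free 5- and 7-hydroxyls on the lower unit | O=C(O[C@@H]1Cc2c(O)cc(O)c([C@@H]3c4c(OCc5ccccc5)cc(OCc5ccccc5)cc4O[C@H](c4ccc(OCc5ccccc5)c(OCc5ccccc5)c4)[C@@H]3O)c2O[C@@H]1c1cc(OCc2ccccc2)c(OCc2ccccc2)c(OCc2ccccc2)c1)c1cc(OCc2ccccc2)c(OCc2ccccc2)c(OCc2ccccc2)c1 | intermediate
22 | CNP0246304.3 | O=C(O[C@@H]1Cc2c(O)cc(O)c([C@@H]3c4c(O)cc(O)cc4O[C@H](c4ccc(O)c(O)c4)[C@@H]3O)c2O[C@@H]1c1cc(O)c(O)c(O)c1)c1cc(O)c(O)c(O)c1 | target

**Count and risks**

Total step count: 15. Longest linear sequence: 12 steps (steps 2 to 8, then 11 to 15); step 1 supplies alcohol 2, and steps 9 and 10 form the short upper-unit branch.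

Steps most likely to fail:

1. Step 8 (proposed new method). The bridged ion may be captured at the exocyclic carbon instead of the ring carbon, so that no ring expansion occurs, or a proton may be lost instead of the carboxylate being taken up. The fallback keeps the same ring A migration but drives it by a semipinacol rearrangement, a known reaction type that cannot return to the five-membered ring; it sets out from 10 and comes back at 14. Ester 10 is hydroxylated at C3 through its potassium enolate (KN(SiMe3)2, then 2-(phenylsulfonyl)-3-phenyloxaziridine, THF, −78 °C) to the tertiary hydroxy ester F1. LiAlH4 at 0 °C reduces it to the 1,2-diol F2, and TsCl/pyridine sulfonylates the primary hydroxyl to the hydroxy tosylate F3. Et3Al in CH2Cl2 at −78 °C then makes the ring A carbon migrate to the CH2 while the carbinol becomes the carbonyl, giving the (2R)-flavan-3-one F4. LiBH(s-Bu)3 at −78 °C reduces F4 from the face away from the 2-aryl group to the 2,3-cis alcohol F5, and esterification with acid 1 (EDC, DMAP, CH2Cl2) gives 14.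

2. Step 11. The arene may attack the C4 cation on the wrong face or through C6, the bulky silyl ethers may slow the attack, and the donor may condense with itself. The fallback replaces steric control by anchimeric control; it sets out from 17 and comes back at 18. Esterification of the 3-hydroxyl with levulinic acid (EDC, DMAP, CH2Cl2) gives the 3-levulinate F6. On activation with TMSOTf the ester carbonyl should close onto C4 from the β-face as a dioxolanylium ion, so that 14 can enter only from the α-face, giving the 3-O-levulinoyl dimer F7. Hydrazine acetate in CH2Cl2/MeOH removes the levulinate without touching the gallate or the aryl silyl ethers and leads back to 18.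

3. Step 13. Hydride may be delivered to the α-face, the doubly benzylic C4 may be enolised, or the flanked carbonyl may react too slowly. The fallback moves the source of stereocontrol from the substrate to the reagent; it sets out from 19 and comes back at 20 and makes no new compound. The ketone is reduced with BH3·SMe2 and a catalytic oxazaborolidine (Corey–Bakshi–Shibata reduction), using the catalyst enantiomer that is matched with β-face delivery. This reagent is not basic and leaves esters and silyl ethers alone.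

Further compounds
F1 | step 8 | methyl (2R,3S)-3-hydroxy-2-[3,4,5-tris(benzyloxy)phenyl]-4,6-bis(triisopropylsilyloxy)-2,3-dihydrobenzofuran-3-carboxylate (hydroxyl trans to the 2-aryl group) | COC(=O)[C@]1(O)c2c(O[Si](C(C)C)(C(C)C)C(C)C)cc(O[Si](C(C)C)(C(C)C)C(C)C)cc2O[C@@H]1c1cc(OCc2ccccc2)c(OCc2ccccc2)c(OCc2ccccc2)c1
F2 | step 8 | 3-(hydroxymethyl)-2-[3,4,5-tris(benzyloxy)phenyl]-4,6-bis(triisopropylsilyloxy)-2,3-dihydrobenzofuran-3-ol (diol from F1, same spatial arrangement) | OC[C@]1(O)c2c(O[Si](C(C)C)(C(C)C)C(C)C)cc(O[Si](C(C)C)(C(C)C)C(C)C)cc2O[C@@H]1c1cc(OCc2ccccc2)c(OCc2ccccc2)c(OCc2ccccc2)c1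
F3 | step 8 | primary p-toluenesulfonate of F2 | Cc1ccc(cc1)S(=O)(=O)OC[C@]1(O)c2c(O[Si](C(C)C)(C(C)C)C(C)C)cc(O[Si](C(C)C)(C(C)C)C(C)C)cc2O[C@@H]1c1cc(OCc2ccccc2)c(OCc2ccccc2)c(OCc2ccccc2)c1
F4 | step 8 | (2R)-2-[3,4,5-tris(benzyloxy)phenyl]-5,7-bis(triisopropylsilyloxy)chroman-3-one | O=C1Cc2c(O[Si](C(C)C)(C(C)C)C(C)C)cc(O[Si](C(C)C)(C(C)C)C(C)C)cc2O[C@@H]1c1cc(OCc2ccccc2)c(OCc2ccccc2)c(OCc2ccccc2)c1
F5 | step 8 | (2R,3R)-2-[3,4,5-tris(benzyloxy)phenyl]-5,7-bis(triisopropylsilyloxy)chroman-3-ol (2,3-cis) | O[C@@H]1Cc2c(O[Si](C(C)C)(C(C)C)C(C)C)cc(O[Si](C(C)C)(C(C)C)C(C)C)cc2O[C@@H]1c1cc(OCc2ccccc2)c(OCc2ccccc2)c(OCc2ccccc2)c1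
F6 | step 11 | (2R,3S,4S)-3-O-levulinoyl-4-(2-ethoxyethoxy)-5,7,3',4'-tetra-O-benzylcatechin | CCOCCO[C@@H]1[C@H](OC(=O)CCC(C)=O)[C@@H](c2ccc(OCc3ccccc3)c(OCc3ccccc3)c2)Oc2cc(OCc3ccccc3)cc(OCc3ccccc3)c21
F7 | step 11 | upper 3-O-levulinate of 18 | O=C(O[C@@H]1Cc2c(O[Si](C(C)C)(C(C)C)C(C)C)cc(O[Si](C(C)C)(C(C)C)C(C)C)c([C@@H]3c4c(OCc5ccccc5)cc(OCc5ccccc5)cc4O[C@H](c4ccc(OCc5ccccc5)c(OCc5ccccc5)c4)[C@H]3OC(=O)CCC(C)=O)c2O[C@@H]1c1cc(OCc2ccccc2)c(OCc2ccccc2)c(OCc2ccccc2)c1)c1cc(OCc2ccccc2)c(OCc2ccccc2)c(OCc2ccccc2)c1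
F0 | step 13 | none | none
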